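## Retrosynthetic overview

- The depside ester between O4 of ring B and the C1' carbonyl of ring A is cut next to last. This gives methyl 2,4-dihydroxy-3,5,6-trimethylbenzoate and 3-formyl-2,4-dimethoxy-5,6-dimethylbenzoic acid. The two ring A methyl ethers are removed in the final step.
- The plan rests on one feature of ring B. The C6 methyl and the C1 carboxyl carbon sit on adjacent ring atoms, and C1 is flanked on its other side by the C2 oxygen. A carbon nucleophile and then an electrophile adding across a 3-alkoxyaryne leave exactly this pattern, so both bonds are cut at once, back to 1-fluoro-3,5-dimethoxy-2,4-dimethylbenzene, CH3MgBr and CO2.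
- The fluoroarene is built from 1-fluoro-3,5-dimethoxybenzene by directed lithiations. Base goes first to a hydrogen flanked by F and OMe, so the methyl beside fluorine is installed first. The second such site is masked as SiMe3 while the methyl between the methoxy groups goes in, and the silane is then removed.
- The ring A acid comes from 4,5-dimethylresorcinol dimethyl ether. The C3' formyl is set by lithiation between the oxygens, and the C1' carboxyl by bromination followed by Br–Li exchange/CO2 on the acetal.
- No ring is formed in the route. Both benzene rings are purchased; ring B is elaborated in the longest line and ring A in parallel.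

Key step: step 5

Assumption: the target is achiral, so no stereodescriptor is needed. Locants C1–C6 refer to ring B (C1 bears CO2Me) and C1'–C6' to ring A (C1' bears the depside carbonyl).

## Route

### Ring B

Step 1
Reactants: 1 1-fluoro-3,5-dimethoxybenzene, 2 iodomethane
Product: 4 1-fluoro-3,5-dimethoxy-2-methylbenzene, via aryllithium 3 (not isolated)
Conditions: n-BuLi, THF, −78 °C; MeI, −78 °C
Reagents that add atoms: iodomethane, CI
Why: Directed ortho-lithiation followed by SN2 methylation: the hydrogen flanked by fluorine and methoxy is the most acidic one of 1, and at −78 °C aryllithium 3 keeps its fluoride long enough to be trapped by MeI.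

Step 2
Reactants: 4 1-fluoro-3,5-dimethoxy-2-methylbenzene
Product: 6 (2-fluoro-4,6-dimethoxy-3-methylphenyl)trimethylsilane, via aryllithium 5 (not isolated)
Conditions: LiN(i-Pr)2, Me3SiCl (present from the start), THF, −78 °C
Reagents that add atoms: chlorotrimethylsilane, C[Si](C)(C)Cl
Why: Directed ortho-lithiation with in situ silyl trapping: the amide base is strong enough only for the remaining hydrogen beside fluorine, not for the one between the two methoxy groups, and the chlorosilane captures aryllithium 5 as it forms, which masks the site reserved for the aryne.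

Step 3
Reactants: 6 (2-fluoro-4,6-dimethoxy-3-methylphenyl)trimethylsilane, 2 iodomethane
Product: 8 (2-fluoro-4,6-dimethoxy-3,5-dimethylphenyl)trimethylsilane, via aryllithium 7 (not isolated)
Conditions: s-BuLi, TMEDA, THF, −78 to −40 °C; MeI, −78 °C
Reagents that add atoms: iodomethane, CI
Why: Directed ortho-lithiation at the only ring C–H left, the one between the two methoxy groups, followed by SN2 methylation; lithium cannot sit beside fluorine in this substrate, so LiF cannot be lost.

Step 4
Reactants: 8 (2-fluoro-4,6-dimethoxy-3,5-dimethylphenyl)trimethylsilane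
Product: 9 1-fluoro-3,5-dimethoxy-2,4-dimethylbenzene
Conditions: CF3CO2H, CH2Cl2, rt
Reagents that add atoms: none
Why: Protodesilylation (ipso electrophilic aromatic substitution): the silicon-bearing carbon is ortho and para to the methoxy groups and sterically compressed, so protonation there and loss of silicon should be fast, while the C–F bond and the ethers are inert to CF3CO2H.

Step 5
Reactants: 9 1-fluoro-3,5-dimethoxy-2,4-dimethylbenzene, 10 methylmagnesium bromide, 11 carbon dioxide
Product: 15 2,4-dimethoxy-3,5,6-trimethylbenzoic acid, via aryllithium 12 (not isolated), via aryne 13 (not isolated), via arylmagnesium bromide 14 (not isolated)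
Conditions: n-BuLi (1.05 equiv), THF, −78 °C; MeMgBr (3 equiv), −78 °C to rt; CO2 (g), 0 °C; aq. HCl
Reagents that add atoms: methylmagnesium bromide, C[Mg]Br; carbon dioxide, O=C=O
Why: n-BuLi removes the single ring hydrogen of 9, which is acidified by the flanking fluorine and methoxy group, and on warming aryllithium 12 expels LiF to give aryne 13, the C1–C6 aryne of ring B. CH3MgBr carbometalates the strained triple bond and the resulting arylmagnesium 14 is carboxylated by CO2, so that C6–CH3 and C1–CO2H are both made in one flask. The closest known reaction type is the three-component coupling of 3,5-dialkoxyarynes, generated from the fluoroarenes with n-BuLi, with Grignard reagents and CO2 to give 6-alkylresorcylic acids. No ring is closed and no stereocentre is formed. The selectivity needed is regiochemical: the sigma-withdrawing C2 methoxy group distorts the aryne so that C6 is the more linear, electrophilic terminus and the negative charge builds up at C1 next to oxygen, where magnesium is also chelated, and the small methyl nucleophile tolerates the C5 methyl group beside C6. Having excess CH3MgBr in the flask before elimination begins keeps 12 from adding to 13.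

Step 6
Reactants: 15 2,4-dimethoxy-3,5,6-trimethylbenzoic acid, 2 iodomethane
Product: 16 methyl 2,4-dimethoxy-3,5,6-trimethylbenzoate
Conditions: MeI, K2CO3, DMF, rt
Reagents that add atoms: iodomethane, CI
Why: SN2 O-alkylation of the carboxylate avoids the tetrahedral intermediate that a Fischer esterification of this di-ortho-substituted acid would require.

Step 7
Reactants: 16 methyl 2,4-dimethoxy-3,5,6-trimethylbenzoate
Product: 17 methyl 2,4-dihydroxy-3,5,6-trimethylbenzoate
Conditions: BCl3 (excess), CH2Cl2, −10 °C to rt; H2O
Reagents that add atoms: none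
Why: Lewis acid aryl methyl ether cleavage: BCl3 removes the C2 ether through chelation with the ester carbonyl and the C4 ether because its two flanking methyl groups twist it out of conjugation and make its oxygen basic, while the methyl ester is left intact.

### Ring A

Step 8
Reactants: 18 4,5-dimethylresorcinol, 2 iodomethane
Product: 19 1,5-dimethoxy-2,3-dimethylbenzene
Conditions: MeI, K2CO3, acetone, reflux
Reagents that add atoms: iodomethane, CI
Why: Williamson ether synthesis on both phenols; methyl ethers survive the organolithium steps and can be taken off at the end with BCl3.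

Step 9
Reactants: 19 1,5-dimethoxy-2,3-dimethylbenzene
Product: 21 2,6-dimethoxy-3,4-dimethylbenzaldehyde, via aryllithium 20 (not isolated)
Conditions: n-BuLi, TMEDA, THF, 0 °C to rt; DMF, 0 °C; aq. HCl
Reagents that add atoms: N,N-dimethylformamide, CN(C)C=O
Why: Directed ortho-lithiation at the position flanked by both methoxy groups, then formylation of the aryllithium with DMF, places the formyl carbon at C3'.

Step 10
Reactants: 21 2,6-dimethoxy-3,4-dimethylbenzaldehyde
Product: 22 3-bromo-2,6-dimethoxy-4,5-dimethylbenzaldehyde
Conditions: NBS, MeCN, 0 °C to rt, dark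
Reagents that add atoms: N-bromosuccinimide, O=C1CCC(=O)N1Br
Why: Electrophilic aromatic bromination at the only free ring position, which is ortho and para to the methoxy groups and meta to the aldehyde; polar conditions in the dark suppress benzylic bromination.

Step 11
Reactants: 22 3-bromo-2,6-dimethoxy-4,5-dimethylbenzaldehyde
Product: 23 2-(3-bromo-2,6-dimethoxy-4,5-dimethylphenyl)-1,3-dioxolane
Conditions: HOCH2CH2OH, p-toluenesulfonic acid (cat.), toluene, reflux, Dean–Stark
Reagents that add atoms: ethylene glycol, OCCO
Why: Acid-catalysed acetalisation with azeotropic removal of water masks the aldehyde against the organolithium reagent of the next step.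

Step 12
Reactants: 23 2-(3-bromo-2,6-dimethoxy-4,5-dimethylphenyl)-1,3-dioxolane, 11 carbon dioxide
Product: 26 3-formyl-2,4-dimethoxy-5,6-dimethylbenzoic acid, via aryllithium 24 (not isolated), via lithium carboxylate 25 (not isolated)
Conditions: n-BuLi, THF, −78 °C; CO2 (g), −78 to 0 °C; 2 M HCl, THF, rt
Reagents that add atoms: carbon dioxide, O=C=O; water, O
Why: Bromine–lithium exchange, carboxylation of the aryllithium and acid hydrolysis of the electron-rich dioxolane during work-up should deliver the formyl acid in one operation.

### Coupling and deprotection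

Step 13
Reactants: 26 3-formyl-2,4-dimethoxy-5,6-dimethylbenzoic acid, 17 methyl 2,4-dihydroxy-3,5,6-trimethylbenzoate
Product: 28 methyl 4-[(3-formyl-2,4-dimethoxy-5,6-dimethylbenzoyl)oxy]-2-hydroxy-3,5,6-trimethylbenzoate, via mixed anhydride 27 (not isolated)
Conditions: (CF3CO)2O, toluene, rt
Reagents that add atoms: none
Why: Mixed-anhydride depside esterification: the alkoxy-rich acid is activated as its trifluoroacetic mixed anhydride and acylates the free C4 hydroxyl, because the C2 hydroxyl is held in a hydrogen bond to the ester carbonyl and is far less nucleophilic.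

Step 14
Reactants: 28 methyl 4-[(3-formyl-2,4-dimethoxy-5,6-dimethylbenzoyl)oxy]-2-hydroxy-3,5,6-trimethylbenzoate
Product: 29 pseudocyphellarin A (methyl 4-[(3-formyl-2,4-dihydroxy-5,6-dimethylbenzoyl)oxy]-2-hydroxy-3,5,6-trimethylbenzoate)
Conditions: BCl3 (excess), CH2Cl2, −78 to 0 °C; H2O
Reagents that add atoms: none
Why: Chelation-assisted BCl3 demethylation: the C2' methoxy group lies between the depside carbonyl and the formyl group and the C4' methoxy group lies beside the formyl group, so both should cleave under conditions that spare the methyl ester, the depside ester and the aldehyde.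

## Compound list

1 | 1-fluoro-3,5-dimethoxybenzene | COc1cc(F)cc(OC)c1 | starting material
2 | iodomethane | CI | starting material
3 | (2-fluoro-4,6-dimethoxyphenyl)lithium | [Li]c1c(F)cc(OC)cc1OC | intermediate
4 | 1-fluoro-3,5-dimethoxy-2-methylbenzene | COc1cc(F)c(C)c(OC)c1 | intermediate
5 | (2-fluoro-4,6-dimethoxy-3-methylphenyl)lithium | [Li]c1c(F)c(C)c(OC)cc1OC | intermediate
6 | (2-fluoro-4,6-dimethoxy-3-methylphenyl)trimethylsilane | C[Si](C)(C)c1c(F)c(C)c(OC)cc1OC | intermediate
7 | [4-fluoro-2,6-dimethoxy-3-methyl-5-(trimethylsilyl)phenyl]lithium | [Li]c1c(OC)c(C)c(F)c([Si](C)(C)C)c1OC | intermediate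
8 | (2-fluoro-4,6-dimethoxy-3,5-dimethylphenyl)trimethylsilane | Cc1c(OC)c(C)c(F)c([Si](C)(C)C)c1OC | intermediate
9 | 1-fluoro-3,5-dimethoxy-2,4-dimethylbenzene | COc1cc(F)c(C)c(OC)c1C | intermediate
10 | methylmagnesium bromide | C[Mg]Br | starting material
11 | carbon dioxide | O=C=O | starting material
12 | (2-fluoro-4,6-dimethoxy-3,5-dimethylphenyl)lithium | [Li]c1c(F)c(C)c(OC)c(C)c1OC | intermediate
13 | 3,5-dimethoxy-4,6-dimethylbenzyne (1,2-didehydro arene) | COC1=C(C)C(OC)=C(C)C#C1 | intermediate
14 | (2,4-dimethoxy-3,5,6-trimethylphenyl)magnesium bromide | COc1c(C)c(OC)c(C)c(C)c1[Mg]Br | intermediate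
15 | 2,4-dimethoxy-3,5,6-trimethylbenzoic acid | COc1c(C)c(OC)c(C)c(C)c1C(=O)O | intermediate
16 | methyl 2,4-dimethoxy-3,5,6-trimethylbenzoate | COC(=O)c1c(C)c(C)c(OC)c(C)c1OC | intermediate
17 | methyl 2,4-dihydroxy-3,5,6-trimethylbenzoate | COC(=O)c1c(C)c(C)c(O)c(C)c1O | intermediate
18 | 4,5-dimethylresorcinol | Cc1cc(O)cc(O)c1C | starting material
19 | 1,5-dimethoxy-2,3-dimethylbenzene | COc1cc(C)c(C)c(OC)c1 | intermediate
20 | (2,6-dimethoxy-3,4-dimethylphenyl)lithium | [Li]c1c(OC)cc(C)c(C)c1OC | intermediate
21 | 2,6-dimethoxy-3,4-dimethylbenzaldehyde | COc1cc(C)c(C)c(OC)c1C=O | intermediate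
22 | 3-bromo-2,6-dimethoxy-4,5-dimethylbenzaldehyde | COc1c(Br)c(C)c(C)c(OC)c1C=O | intermediate
23 | 2-(3-bromo-2,6-dimethoxy-4,5-dimethylphenyl)-1,3-dioxolane | COc1c(Br)c(C)c(C)c(OC)c1C2OCCO2 | intermediate
24 | [3-(1,3-dioxolan-2-yl)-2,4-dimethoxy-5,6-dimethylphenyl]lithium | [Li]c1c(C)c(C)c(OC)c(C2OCCO2)c1OC | intermediate
25 | lithium 3-(1,3-dioxolan-2-yl)-2,4-dimethoxy-5,6-dimethylbenzoate | [Li+].[O-]C(=O)c1c(C)c(C)c(OC)c(C2OCCO2)c1OC | intermediate
26 | 3-formyl-2,4-dimethoxy-5,6-dimethylbenzoic acid | COc1c(C)c(C)c(C(=O)O)c(OC)c1C=O | intermediate
27 | 3-formyl-2,4-dimethoxy-5,6-dimethylbenzoic trifluoroacetic anhydride | COc1c(C)c(C)c(C(=O)OC(=O)C(F)(F)F)c(OC)c1C=O | intermediate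
28 | methyl 4-[(3-formyl-2,4-dimethoxy-5,6-dimethylbenzoyl)oxy]-2-hydroxy-3,5,6-trimethylbenzoate | COC(=O)c1c(C)c(C)c(OC(=O)c2c(C)c(C)c(OC)c(C=O)c2OC)c(C)c1O | intermediate
29 | pseudocyphellarin A | COC(=O)c1c(C)c(C)c(OC(=O)c2c(C)c(C)c(O)c(C=O)c2O)c(C)c1O | target

## Step count and risks

Total step count: 14.
Longest linear sequence: 9 (steps 1–7, 13, 14).

**Step 5 (key step).**
- What may go wrong: the aryne may be intercepted by its own aryllithium precursor or by residual n-BuLi faster than by CH3MgBr. The methyl group may enter partly at C1. The crowded arylmagnesium may be protonated before it is carboxylated.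
- Fallback, from 9 back to 15: the two bonds are made in the opposite order and without an aryne. Compound 9 is lithiated as before, but CO2 is passed in at −78 °C, before LiF can leave. This gives 2-fluoro-4,6-dimethoxy-3,5-dimethylbenzoic acid F1. Excess CH3MgBr in THF at reflux then replaces the ortho fluoride of the magnesium carboxylate by carboxylate-assisted addition–elimination (nucleophilic aromatic substitution on an unprotected 2-fluorobenzoic acid), which gives 15.

**Step 3.**
- What may go wrong: s-BuLi may attack silicon, which would strip the blocking group and release an aryllithium that loses LiF uncontrolled. A benzylic or silyl methyl group may be metalated instead of the ring. Deprotonation may be sluggish because both methoxy groups are pushed out of the ring plane.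
- Fallback, from 4 back to aryllithium 12 in step 5: the site beside fluorine is blocked by bromine, and the missing methyl group is brought in by electrophilic chemistry.
  - NBS in MeCN should brominate 4 para to the C3 methoxy group to give 1-bromo-2-fluoro-4,6-dimethoxy-3-methylbenzene F2.
  - Rieche formylation (Cl2CHOCH3, TiCl4, CH2Cl2, 0 °C) at the only remaining C–H gives 3-bromo-4-fluoro-2,6-dimethoxy-5-methylbenzaldehyde F3.
  - Ionic reduction (Et3SiH, CF3CO2H) gives 1-bromo-2-fluoro-4,6-dimethoxy-3,5-dimethylbenzene F4.
  - Bromine–lithium exchange of F4 with n-BuLi at −78 °C forms 12 directly, and the key step continues unchanged.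

**Step 13.**
- What may go wrong: acyl transfer between a di-ortho-substituted acid and a phenol flanked by two methyl groups may be slow. Trifluoroacetylation of the phenol or acylation at the C2 hydroxyl could then compete.
- Fallback, from 26 back to 29: deprotection is moved before the coupling. BCl3 in CH2Cl2 converts 26 into 3-formyl-2,4-dihydroxy-5,6-dimethylbenzoic acid F5. Its ortho hydroxyl is smaller than a methoxy group, and both of its hydroxyls are locked in hydrogen bonds to the formyl and carboxyl groups, so self-condensation is not expected. Carbodiimide condensation of F5 with 17 (dicyclohexylcarbodiimide, toluene, rt) should give 29 directly and bypass 28.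

## Further compounds

F1 | step 5 | 2-fluoro-4,6-dimethoxy-3,5-dimethylbenzoic acid | COc1c(C)c(OC)c(C(=O)O)c(F)c1C
F2 | step 3 | 1-bromo-2-fluoro-4,6-dimethoxy-3-methylbenzene | COc1cc(OC)c(Br)c(F)c1C
F3 | step 3 | 3-bromo-4-fluoro-2,6-dimethoxy-5-methylbenzaldehyde | COc1c(C=O)c(OC)c(Br)c(F)c1C
F4 | step 3 | 1-bromo-2-fluoro-4,6-dimethoxy-3,5-dimethylbenzene | COc1c(C)c(OC)c(Br)c(F)c1C
F5 | step 13 | 3-formyl-2,4-dihydroxy-5,6-dimethylbenzoic acid | Cc1c(C)c(C(=O)O)c(O)c(C=O)c1O
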